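The route rests on cutting the two aryl–CH2 bonds that hold the prenyl groups at C3 of ring A and C3′ of ring B, each carbon lying between two oxygen-bearing ring carbons. One double Suzuki–Miyaura coupling of the 3,3′-dibromide with prenylboronic acid pinacol ester forms both bonds as the last skeletal operation, so the acid-sensitive alkenes never meet the Friedel–Crafts and bromination chemistry used earlier. Its precursor is the hexa-MOM ether of the dibromo bis-acyl dimer, assembled from two phloroglucinol monomers that are acylated and monobrominated first and only then joined at the methine, which keeps the rings distinct when that stereocentre is created.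

Key step: step 9

Remark: ring A is the 2-methylbutanoyl ring and ring B the isobutyryl ring (primed numbers); in each ring C1 carries the acyl group, C2, C4 and C6 carry oxygen, C3 carries bromine and later the prenyl group, and C5 carries the bridging methine. Both stereocentres of the target are (R) by CIP analysis of its SMILES, so (R)-2-methylbutanoic acid is the matching acid.

Step 1
Reactants: 1 phloroglucinol; 2 (R)-2-methylbutanoic acid
Product: 4 (2R)-2-methyl-1-(2,4,6-trihydroxyphenyl)butan-1-one, via (R)-2-methylbutanoyl chloride 3 (not isolated)
Conditions: 2, (COCl)2, cat. DMF, CH2Cl2, 0 °C to rt; then 1, AlCl3 (3.5 equiv), PhNO2/CH2Cl2, 0 °C to rt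
Reagents that add atoms: none
Why: Friedel–Crafts C-acylation of the threefold-activated ring by the acyl chloride–AlCl3 complex should stop after one acyl group because the chelated ketone deactivates the ring, and the α-stereocentre of the acid should be carried through unchanged because no base is present and the temperature stays at or below ambient.

Step 2
Reactants: 1 phloroglucinol; 5 isobutyryl chloride
Product: 6 2-methyl-1-(2,4,6-trihydroxyphenyl)propan-1-one
Conditions: AlCl3 (3.5 equiv), PhNO2/CH2Cl2, 0 °C to rt
Reagents that add atoms: none
Why: The same Friedel–Crafts acylation installs the ring B acyl group on free phloroglucinol, before any acid-labile group exists, and again stops at the mono-ketone.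

Step 3
Reactants: 4 (2R)-2-methyl-1-(2,4,6-trihydroxyphenyl)butan-1-one
Product: 7 (2R)-1-(3-bromo-2,4,6-trihydroxyphenyl)-2-methylbutan-1-one
Conditions: NBS (1.0 equiv, slow addition), THF, −78 to −30 °C
Reagents that add atoms: N-bromosuccinimide, O=C1CCC(=O)N1Br
Why: Electrophilic aromatic bromination takes place at one of the two equivalent free ring carbons, and one equivalent of NBS at low temperature should favour the monobromide because the first bromine lowers the nucleophilicity of the remaining position, any dibromide being removed by chromatography.

Step 4
Reactants: 6 2-methyl-1-(2,4,6-trihydroxyphenyl)propan-1-one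
Product: 8 1-(3-bromo-2,4,6-trihydroxyphenyl)-2-methylpropan-1-one
Conditions: NBS (1.0 equiv, slow addition), THF, −78 to −30 °C
Reagents that add atoms: N-bromosuccinimide, O=C1CCC(=O)N1Br
Why: The same electrophilic monobromination marks C3′ of ring B and leaves C5′ as the only free ring carbon, so that later C–C bond formation on this ring can occur at one place only.

Step 5
Reactants: 9 6-methylheptanoic acid
Product: 11 6-methylheptanal, via 6-methylheptanoyl chloride 10 (not isolated)
Conditions: (COCl)2, cat. DMF, CH2Cl2, rt; then LiAlH(OtBu)3 (1.05 equiv), THF, −78 °C
Reagents that add atoms: none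
Why: Partial reduction of an acid chloride by the hindered hydride LiAlH(OtBu)3 should stop at the aldehyde at −78 °C because the reagent delivers a single hydride and reduces the aldehyde far more slowly than the acyl chloride.

Step 6
Reactants: 8 1-(3-bromo-2,4,6-trihydroxyphenyl)-2-methylpropan-1-one; 11 6-methylheptanal
Product: 12 1-{3-bromo-2,4,6-trihydroxy-5-[6-methyl-1-(4-methylbenzenesulfonyl)heptyl]phenyl}-2-methylpropan-1-one (racemic at the sulfonyl-bearing carbon)
Conditions: TolSO2Na (2 equiv), HCO2H/H2O (1:1), rt
Reagents that add atoms: sodium p-toluenesulfinate, Cc1ccc(cc1)S(=O)[O-].[Na+]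
Why: In this three-component sulfonylalkylation of a phenol, acid-promoted hydroxyalkylation at C5′ (the only free ring carbon of 8) gives a benzylic carbinol that ionises and should be captured at sulfur by the excess sulfinate faster than by a second molecule of 8, the bromine at C3′ ruling out bis-adducts and oligomers; the new carbon is left racemic on purpose because it becomes planar again in step 7.

Step 7
Reactants: 12 1-{3-bromo-2,4,6-trihydroxy-5-[6-methyl-1-(4-methylbenzenesulfonyl)heptyl]phenyl}-2-methylpropan-1-one; 7 (2R)-1-(3-bromo-2,4,6-trihydroxyphenyl)-2-methylbutan-1-one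
Product: 14 (2R)-1-{3-bromo-5-[(1R)-1-(3-bromo-2,4,6-trihydroxy-5-(2-methylpropanoyl)phenyl)-6-methylheptyl]-2,4,6-trihydroxyphenyl}-2-methylbutan-1-one (3,3′-dibromo bis-acyl dimer as free hexaphenol), via ring B ortho-quinone methide 13 (not isolated)
Conditions: cinchona-derived bifunctional squaramide (3,5-bis(trifluoromethyl)phenyl squaramide of 9-amino-9-deoxy-epi-quinidine or 9-amino-9-deoxy-epi-quinine, 10 mol %), powdered K2HPO4 (2 equiv), CH2Cl2, −20 °C
Reagents that add atoms: none
Why: Proposed new method: the quinuclidine nitrogen of the catalyst deprotonates a phenol of 12 and triggers E1cB loss of sulfinate to give quinone methide 13, whose carbonyl is held by the squaramide N–H bonds while the protonated quinuclidine pairs with the phenoxide of 7, so that C5 of ring A (its only free carbon) should be delivered to one face of the exocyclic C=C and rearomatisation of both rings should make the addition irreversible at −20 °C, the new methine being set by the catalyst (the quinidine- or quinine-derived pseudo-enantiomer is chosen by experiment so that the (R)-methine forms) and not by the remote acyl stereocentre; the closest known reaction type is the bifunctional squaramide-catalysed enantioselective Friedel–Crafts-type conjugate addition of naphthols and other hydroxyarenes to ortho-quinone methides released from 2-(1-sulfonylalkyl)phenols, here extended to two fully substituted acylphloroglucinols.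

Step 8
Reactants: 14 3,3′-dibromo bis-acyl dimer (free hexaphenol)
Product: 15 hexakis(methoxymethyl) ether of 14, (R)-methine and (R)-α-carbon (3,3′-dibromo bis-acyl dimer hexa-MOM ether)
Conditions: NaH (7 equiv), MOMCl (9 equiv), DMF, 0 °C
Reagents that add atoms: chloromethyl methyl ether, COCCl
Why: Sixfold Williamson-type O-alkylation of the sodium phenoxides by the small, hard electrophile MOMCl should cap every oxygen, including the chelated ones, in an aprotic medium at 0 °C in which neither retro-conjugate cleavage at the doubly benzylic methine nor enolisation of the hindered ring A ketone is expected.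

Step 9
Reactants: 15 3,3′-dibromo bis-acyl dimer hexa-MOM ether; 16 prenylboronic acid pinacol ester
Product: 17 hexakis(methoxymethyl) ether of the target (3,3′-diprenyl bis-acyl dimer hexa-MOM ether), (R)-methine and (R)-α-carbon
Conditions: Pd(OAc)2 (10 mol %), tBuXPhos (20 mol %), 16 (4 equiv), K3PO4 (aq, 6 equiv), THF, 40–60 °C
Reagents that add atoms: none
Why: Pd(OAc)2 is reduced in the flask to a zerovalent palladium–tBuXPhos complex that inserts into each C3–Br bond; the resulting divalent arylpalladium species accepts the allyl group from the phosphate-activated boronate, and the σ-allyl complex so formed interconverts with its π-allyl isomer faster than it eliminates, so the very bulky di-tert-butylphosphine should steer reductive elimination to the unsubstituted CH2 terminus and give the linear prenyl arene. The closest known reaction type is the ligand-controlled Suzuki–Miyaura coupling of aryl bromides with 3,3-disubstituted allylboronic esters, in which bulky biaryl phosphines give the α (linear) product. No ring is closed and no stereocentre is created: the methine and the α-carbon of the 2-methylbutanoyl group are spectators, the latter shielded from enolisation under the weak phosphate base by the twisted di-ortho-substituted ketone. The selectivity required is α- over γ-transfer of the allyl unit (prenyl against 1,1-dimethylallyl) on both rings, and it is secured by the ligand and reinforced by the two MOM ethers that flank each bromine and make the branched reductive elimination more congested still. Site selectivity needs no control because bromine sits only on C3 and C3′ and every other ring carbon is substituted, which rules out O-prenylation and dearomatising C-prenylation.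

Step 10
Reactants: 17 3,3′-diprenyl bis-acyl dimer hexa-MOM ether
Product: 18 (2R)-1-{2,4,6-trihydroxy-3-[(1R)-1-(2,4,6-trihydroxy-3-(2-methylpropanoyl)-5-(3-methylbut-2-en-1-yl)phenyl)-6-methylheptyl]-5-(3-methylbut-2-en-1-yl)phenyl}-2-methylbutan-1-one (CNP0279787.1)
Conditions: HCl (3 M aq)/MeOH, rt
Reagents that add atoms: none
Why: Acid-catalysed acetal exchange with methanol should free all six phenols at ambient temperature, conditions that trisubstituted prenyl alkenes ortho to phenols are expected to survive, while the acyl-deactivated rings resist ipso-protonation at the methine and the α-stereocentre is not enolised.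

Compound list
1 | phloroglucinol | Oc1cc(O)cc(O)c1 | starting material
2 | (R)-2-methylbutanoic acid | CC[C@@H](C)C(=O)O | starting material
3 | (R)-2-methylbutanoyl chloride | CC[C@@H](C)C(=O)Cl | intermediate
4 | (2R)-2-methyl-1-(2,4,6-trihydroxyphenyl)butan-1-one | CC[C@@H](C)C(=O)c1c(O)cc(O)cc1O | intermediate
5 | isobutyryl chloride | CC(C)C(=O)Cl | starting material
6 | 2-methyl-1-(2,4,6-trihydroxyphenyl)propan-1-one | CC(C)C(=O)c1c(O)cc(O)cc1O | intermediate
7 | (2R)-1-(3-bromo-2,4,6-trihydroxyphenyl)-2-methylbutan-1-one | CC[C@@H](C)C(=O)c1c(O)c(Br)c(O)cc1O | intermediate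
8 | 1-(3-bromo-2,4,6-trihydroxyphenyl)-2-methylpropan-1-one | CC(C)C(=O)c1c(O)c(Br)c(O)cc1O | intermediate
9 | 6-methylheptanoic acid | CC(C)CCCCC(=O)O | starting material
10 | 6-methylheptanoyl chloride | CC(C)CCCCC(=O)Cl | intermediate
11 | 6-methylheptanal | CC(C)CCCCC=O | intermediate
12 | 1-{3-bromo-2,4,6-trihydroxy-5-[6-methyl-1-(4-methylbenzenesulfonyl)heptyl]phenyl}-2-methylpropan-1-one (racemic) | CC(C)C(=O)c1c(O)c(Br)c(O)c(C(CCCCC(C)C)S(=O)(=O)c2ccc(C)cc2)c1O | intermediate
13 | 2-bromo-3,5-dihydroxy-4-(2-methylpropanoyl)-6-(6-methylheptylidene)cyclohexa-2,4-dien-1-one (ring B ortho-quinone methide) | CC(C)C(=O)C1=C(O)C(=CCCCCC(C)C)C(=O)C(Br)=C1O | intermediate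
14 | 3,3′-dibromo bis-acyl dimer, free hexaphenol, (R)-methine, (R)-α-carbon | CC[C@@H](C)C(=O)c1c(O)c(Br)c(O)c([C@H](CCCCC(C)C)c2c(O)c(Br)c(O)c(C(=O)C(C)C)c2O)c1O | intermediate
15 | 3,3′-dibromo bis-acyl dimer hexa-MOM ether, (R)-methine, (R)-α-carbon | CC[C@@H](C)C(=O)c1c(OCOC)c(Br)c(OCOC)c([C@H](CCCCC(C)C)c2c(OCOC)c(Br)c(OCOC)c(C(=O)C(C)C)c2OCOC)c1OCOC | intermediate
16 | prenylboronic acid pinacol ester | CC(C)=CCB1OC(C)(C)C(C)(C)O1 | starting material
17 | hexa-MOM ether of the target, (R)-methine, (R)-α-carbon | CC[C@@H](C)C(=O)c1c(OCOC)c(CC=C(C)C)c(OCOC)c([C@H](CCCCC(C)C)c2c(OCOC)c(CC=C(C)C)c(OCOC)c(C(=O)C(C)C)c2OCOC)c1OCOC | intermediate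
18 | CNP0279787.1, (R)-methine, (R)-α-carbon | CC[C@@H](C)C(=O)c1c(O)c(CC=C(C)C)c(O)c([C@H](CCCCC(C)C)c2c(O)c(CC=C(C)C)c(O)c(C(=O)C(C)C)c2O)c1O | target

Total step count: 10 steps.
Longest linear sequence: 7 steps (steps 2, 4, 6, 7, 8, 9 and 10, from phloroglucinol).

Steps most likely to fail

1. Step 7. The addition to the planar quinone methide may proceed with poor facial selectivity, because an uncatalysed pathway through the free, acidic phenols or equilibration between the tautomeric forms of the quinone methide can bypass the catalyst. The fallback uses known chemistry and replaces catalyst control by separation. It sets out from 12 and 7: release of the quinone methide with NaOAc in MeCN at rt and uncatalysed Friedel–Crafts-type addition should give the dibromo dimer as both methine epimers F1. NaH/MOMCl in DMF at 0 °C should convert this into the epimeric hexa-MOM ethers F2. The two epimers are diastereomers because the ring A acyl centre is fixed as (R), and preparative HPLC on a polysaccharide chiral stationary phase should separate the wanted compound from the (S)-methine epimer F3. The fallback comes back to the route at 15.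

2. Step 9. Allyl transfer may occur through the γ-carbon and install 1,1-dimethylallyl groups, or the coupling may stall after the first ring through reduction of the second C–Br bond at the congested carbon. The fallback sets out from 15: a double Stille coupling with allyltributylstannane (Pd(PPh3)4, DMF, 100 °C) should give the 3,3′-diallyl hexa-MOM ether F4, for which no α/γ question arises. Olefin cross-metathesis with 2-methylbut-2-ene (second-generation Grubbs catalyst, CH2Cl2, 40 °C) should then turn both allyl groups into prenyl groups. The fallback comes back to the route at 17.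

3. Step 6. The benzylic cation or quinone methide may be intercepted by a second molecule of the phenol instead of by sulfinate, or the aldehyde may self-condense in the acidic medium. The fallback sets out from 8 and 11: a Mannich (Betti-type) condensation with morpholine in EtOH at rt delivers the iminium electrophile directly and should give the morpholine Mannich base F5. Heating F5 with TolSO2Na in aqueous AcOH at 60 °C should exchange the amine for the sulfonyl group by elimination–addition. The fallback comes back to the route at 12.

Further compounds
F1 | step 7 | 3,3′-dibromo bis-acyl dimer as free hexaphenol, both methine epimers, (R)-α-carbon | CC[C@@H](C)C(=O)c1c(O)c(Br)c(O)c(C(CCCCC(C)C)c2c(O)c(Br)c(O)c(C(=O)C(C)C)c2O)c1O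
F2 | step 7 | hexa-MOM ether of F1, both methine epimers, (R)-α-carbon | CC[C@@H](C)C(=O)c1c(OCOC)c(Br)c(OCOC)c(C(CCCCC(C)C)c2c(OCOC)c(Br)c(OCOC)c(C(=O)C(C)C)c2OCOC)c1OCOC
F3 | step 7 | (S)-methine epimer of 15 | CC[C@@H](C)C(=O)c1c(OCOC)c(Br)c(OCOC)c([C@@H](CCCCC(C)C)c2c(OCOC)c(Br)c(OCOC)c(C(=O)C(C)C)c2OCOC)c1OCOC
F4 | step 9 | 3,3′-diallyl bis-acyl dimer hexa-MOM ether, (R)-methine, (R)-α-carbon | CC[C@@H](C)C(=O)c1c(OCOC)c(CC=C)c(OCOC)c([C@H](CCCCC(C)C)c2c(OCOC)c(CC=C)c(OCOC)c(C(=O)C(C)C)c2OCOC)c1OCOC
F5 | step 6 | 1-{3-bromo-2,4,6-trihydroxy-5-[6-methyl-1-(morpholin-4-yl)heptyl]phenyl}-2-methylpropan-1-one (racemic) | CC(C)C(=O)c1c(O)c(Br)c(O)c(C(CCCCC(C)C)N2CCOCC2)c1O
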